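**Retrosynthetic overview**

1. Target 12 is (R)-8-hydroxy-3-(11-hydroxyundecyl)-6-methoxyisochroman-1-one; the last step unmasks O8–H (from OMe) and the chain OH (from OTBS).
2. Key disconnection C4–C4a: lactone ring B is closed onto the preformed benzene ring A by a palladium/norbornene C–H alkylation of open-chain ester 10. An iodine at C5 starts the relay and is replaced by H in the same operation.
3. Enabling feature: C4a–H lies between C8a (ester anchor) and C5. C5 is para to O8 and ortho to O6, so it is iodinated selectively; its other neighbour C6 carries OMe, so C4a is the only position the palladacycle can reach.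
4. Ester bond C1–O2 by Steglich coupling of acid 9 with iodohydrin 7; the C3 stereocentre comes from (R)-epichlorohydrin and the chain from a C10 Grignard reagent.
5. Ring order: ring A is bought; ring B is the only ring formed (step 6).

Key step: step 6

Remark: compounds 1, 3 and 8 are taken as commercial; isochromanone locants (C1, O2, C3, C4, C4a to C8a) are used for all intermediates.

**Route**

Step 1
Reactants: 1 10-bromodecan-1-ol
Product: 2 (10-bromodecyloxy)(tert-butyl)dimethylsilane
Conditions: TBSCl, imidazole, CH2Cl2, 0 °C to rt
Reagents that add atoms: tert-butyldimethylsilyl chloride, CC(C)(C)[Si](C)(C)Cl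
Why: Imidazole-promoted silylation of a primary alcohol, under which the primary bromide is inert.

Step 2
Reactants: 2 (10-bromodecyloxy)(tert-butyl)dimethylsilane; 3 (R)-epichlorohydrin
Product: 6 (R)-tert-butyldimethyl{[11-(oxiran-2-yl)undecyl]oxy}silane, via Grignard reagent 4 (not isolated), via chlorohydrin 5 (not isolated)
Conditions: Mg, THF, 40 °C; CuI (10 mol %), 3, THF, −40 to 0 °C; sat. aq. NH4Cl; then 2 M NaOH, THF/MeOH, 0 °C to rt
Reagents that add atoms: none
Why: The copper-catalysed Grignard opening (SN2) attacks the unsubstituted oxirane carbon of 3, and the Williamson closure of chlorohydrin 5 occurs at the CH2Cl carbon, so neither event breaks a bond at the stereocentre and the (R) configuration of 3 should be carried into 6.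

Step 3
Reactants: 6 (R)-tert-butyldimethyl{[11-(oxiran-2-yl)undecyl]oxy}silane
Product: 7 (R)-13-[(tert-butyldimethylsilyl)oxy]-1-iodotridecan-2-ol
Conditions: LiI, AcOH, THF, rt, dark
Reagents that add atoms: lithium iodide, [Li+].[I-]
Why: Acid-assisted SN2 opening of a terminal epoxide by iodide at the primary carbon (halohydrin formation), which leaves the carbinol stereocentre untouched.

Step 4
Reactants: 8 2,4-dimethoxybenzoic acid
Product: 9 5-iodo-2,4-dimethoxybenzoic acid
Conditions: NIS, CF3CO2H (cat.), MeCN, rt
Reagents that add atoms: N-iodosuccinimide, O=C1CCC(=O)N1I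
Why: Electrophilic aromatic iodination should go to C5 of the acid, which is para to the 2-methoxy and ortho to the 4-methoxy group, whereas C3 is flanked by two methoxy groups and C6 is not activated.

Step 5
Reactants: 7 (R)-13-[(tert-butyldimethylsilyl)oxy]-1-iodotridecan-2-ol; 9 5-iodo-2,4-dimethoxybenzoic acid
Product: 10 (R)-13-[(tert-butyldimethylsilyl)oxy]-1-iodotridecan-2-yl 5-iodo-2,4-dimethoxybenzoate
Conditions: DCC, DMAP (cat.), CH2Cl2, 0 °C to rt
Reagents that add atoms: none
Why: Steglich esterification acylates the secondary hydroxyl without breaking its C–O bond, so the configuration is retained.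

Step 6
Reactants: 10 (R)-13-[(tert-butyldimethylsilyl)oxy]-1-iodotridecan-2-yl 5-iodo-2,4-dimethoxybenzoate
Product: 11 (R)-3-{11-[(tert-butyldimethylsilyl)oxy]undecyl}-6,8-dimethoxyisochroman-1-one
Conditions: Pd(OAc)2 (10 mol %), P(2-furyl)3 (20 mol %), norbornene (2 equiv), Cs2CO3 (3 equiv), HCO2Na (1.5 equiv), MeCN, 90 °C, 0.01 M, slow addition of 10
Reagents that add atoms: none
Why: Zerovalent palladium inserts into the aryl C5–I bond, norbornene inserts and carbonate-assisted C–H palladation at C4a gives a five-membered aryl–norbornyl palladacycle of divalent palladium, which is alkylated at C4a by the tethered primary iodide (oxidative addition to tetravalent palladium, then C(sp2)–C(sp3) reductive elimination); norbornene is then expelled by β-carbon elimination and formate transfers hydride to C5 with loss of CO2. The closest known reaction type is the Catellani ortho-alkylation of ortho-substituted aryl iodides with ipso hydride termination, including its ring-forming variants in which the alkyl halide hangs from the meta position. Ring B (the δ-lactone) closes by intramolecular substitution at the primary carbon C4, a 6-exo-tet closure in net terms that passes through a seven-membered palladacycle and needs the s-trans (lactone-like) ester rotamer, hence the high dilution. No stereocentre is formed, and C3 keeps its configuration because only the neighbouring CH2–I bond reacts. The step needs site selectivity for C4a over C7 and chemoselectivity between two C–I bonds: the palladacycle can only reach the two positions ortho to C5, of which C6 carries OMe, and zerovalent palladium inserts into the aryl iodide much faster than into the alkyl iodide.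

Step 7
Reactants: 11 (R)-3-{11-[(tert-butyldimethylsilyl)oxy]undecyl}-6,8-dimethoxyisochroman-1-one
Product: 12 (R)-8-hydroxy-3-(11-hydroxyundecyl)-6-methoxyisochroman-1-one
Conditions: BCl3 (4 equiv), CH2Cl2, −78 to 0 °C; then MeOH, rt
Reagents that add atoms: none
Why: BCl3 chelates between the lactone carbonyl and the peri C8 methoxy group and should cleave only that methyl ether (chelation-controlled Lewis-acid demethylation), leaving the C6 methoxy group alone, while the boron chloride and the methanolic HCl formed on quenching remove the primary silyl ether.

**Compound list**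

1 | 10-bromodecan-1-ol | OCCCCCCCCCCBr | starting material
2 | (10-bromodecyloxy)(tert-butyl)dimethylsilane | CC(C)(C)[Si](C)(C)OCCCCCCCCCCBr | intermediate
3 | (R)-epichlorohydrin, (R)-2-(chloromethyl)oxirane | ClC[C@H]1CO1 | starting material
4 | {10-[(tert-butyldimethylsilyl)oxy]decyl}magnesium bromide | CC(C)(C)[Si](C)(C)OCCCCCCCCCC[Mg]Br | intermediate (not isolated)
5 | (R)-13-[(tert-butyldimethylsilyl)oxy]-1-chlorotridecan-2-ol | ClC[C@H](O)CCCCCCCCCCCO[Si](C)(C)C(C)(C)C | intermediate (not isolated)
6 | (R)-tert-butyldimethyl{[11-(oxiran-2-yl)undecyl]oxy}silane | C1[C@@H](CCCCCCCCCCCO[Si](C)(C)C(C)(C)C)O1 | intermediate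
7 | (R)-13-[(tert-butyldimethylsilyl)oxy]-1-iodotridecan-2-ol | IC[C@H](O)CCCCCCCCCCCO[Si](C)(C)C(C)(C)C | intermediate
8 | 2,4-dimethoxybenzoic acid | COc1ccc(C(=O)O)c(OC)c1 | starting material
9 | 5-iodo-2,4-dimethoxybenzoic acid | COc1cc(OC)c(cc1I)C(=O)O | intermediate
10 | (R)-13-[(tert-butyldimethylsilyl)oxy]-1-iodotridecan-2-yl 5-iodo-2,4-dimethoxybenzoate | COc1cc(OC)c(cc1I)C(=O)O[C@@H](CI)CCCCCCCCCCCO[Si](C)(C)C(C)(C)C | intermediate
11 | (R)-3-{11-[(tert-butyldimethylsilyl)oxy]undecyl}-6,8-dimethoxyisochroman-1-one | COc1cc(OC)c2c(c1)C[C@@H](CCCCCCCCCCCO[Si](C)(C)C(C)(C)C)OC2=O | intermediate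
12 | (R)-8-hydroxy-3-(11-hydroxyundecyl)-6-methoxyisochroman-1-one | COc1cc(O)c2c(c1)C[C@@H](CCCCCCCCCCCO)OC2=O | target

**Step count**

Total steps: 7. Longest linear sequence: 6 steps (steps 1, 2, 3, 5, 6, 7); step 4 is a one-step side branch.

**Steps most likely to fail**

Step 6. The annulation may fail in three ways:
- hydride reduction at C5 before the C–H alkylation has taken place;
- β-acyloxy elimination from the palladium-bound C4;
- intermolecular alkylation and oligomerisation, because the ester prefers its s-cis rotamer.

In that case the order of bond formation would be reversed. The fallback sets out from epoxide 6 and acid 8: heating both with Pd(OAc)2 and KOAc in (CF3)2CHOH at 75 °C should bring about carboxylate-directed ortho C–H palladation by divalent palladium at the only free ortho position of 8, SN2-type opening of the epoxide at its CH2 terminus and spontaneous lactonisation. This would give lactone 11 directly with the C3 configuration retained, and the route resumes at step 7. This path makes no compound outside the list (F0).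

Step 5. The acylation may fail through base-induced reclosure of the iodohydrin to epoxide 6, or through alkylation of DMAP by the primary iodide. In that case the iodide would be introduced after the acylation. The fallback sets out from chlorohydrin 5, isolated by stopping step 2 before the NaOH treatment. Esterification of 5 with acid 9 (DCC, DMAP, CH2Cl2) should give (R)-13-[(tert-butyldimethylsilyl)oxy]-1-chlorotridecan-2-yl 5-iodo-2,4-dimethoxybenzoate F1. A Finkelstein exchange (NaI, butanone, reflux) then converts F1 into ester 10, where the route resumes.

Step 7. The one-pot unmasking may fail through incomplete desilylation, chlorination of the primary carbinol, or further demethylation at O6. In that case the two groups would be removed in separate, orthogonal operations. The fallback sets out from lactone 11: fluoride (TBAF, AcOH, THF, rt) should cleave only the silyl ether to give (R)-3-(11-hydroxyundecyl)-6,8-dimethoxyisochroman-1-one F2. Treatment of F2 with BCl3 (CH2Cl2, −78 °C, aqueous work-up) should then remove only the chelated C8 methyl group and give target 12.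

Further compounds
F0 | step 6 | none | none
F1 | step 5 | (R)-13-[(tert-butyldimethylsilyl)oxy]-1-chlorotridecan-2-yl 5-iodo-2,4-dimethoxybenzoate | COc1cc(OC)c(cc1I)C(=O)O[C@@H](CCl)CCCCCCCCCCCO[Si](C)(C)C(C)(C)C
F2 | step 7 | (R)-3-(11-hydroxyundecyl)-6,8-dimethoxyisochroman-1-one | COc1cc(OC)c2c(c1)C[C@@H](CCCCCCCCCCCO)OC2=O
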